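The vessel is closed and stirred and starts with none of the solid electrophile in solution. The readings of solid electrophile and product, and my reckoning from them, are given as fractions of a charge of solid electrophile.

in all of them: free base 0.645 M

| run | solid electrophile | protonated nucleophile | remark | time |
|---|---|---|---|---|
| amber | 0.43 M | 0.32 M | run made earlier |  |
| grey | 0.43 M | 0.48 M | run made earlier |  |
| ochre | 0.86 M | 0.645 M | run made earlier |  |
| flask | 0.43 M | 0.645 M |  | 6.0 h |

- amber (time / h: solid electrophile / %, product / %): 0.500: 90.6, 2.0; 1.00: 81.7, 5.2; 1.50: 75.3, 8.1; 2.50: 63.4, 12.2; 4.00: 53.3, 15.1; 8.00: 42.2, 17.6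
- grey (time / h: solid electrophile / %, product / %): 0.500: 89.7, 2.2; 1.00: 82.6, 6.0; 1.50: 74.5, 9.8; 2.50: 64.2, 13.4; 4.00: 52.6, 19.2; 8.00: 37.9, 22.8
- ochre (time / h: solid electrophile / %, product / %): 1.33: 88.4, 4.0; 3.00: 78.4, 9.0; 4.00: 75.4, 9.0; 6.00: 71.1, 10.0; 8.00: 69.6, 10.6

(readings scatter by 0.5 percentage points)

* part of the solid electrophile that has reacted (what has only dissolved counts as not reacted) at 6.0 h
* share of the unused nucleophile that is free and not bound as protonated nucleophile, at 6.0 h

- the earlier runs were read with a standard deviation of 0.5 percentage points
- at the start none of the solid electrophile is in solution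
- what has only dissolved of solid electrophile counts as not reacted
- the earlier runs do not show how much of nucleophile is bound; that part of a forecast is a guess

This is my own reckoning of the product curve for the flask:

1. Start: the grey run has the flask's charges of solid electrophile and free base. It begins at 0.0440 h⁻¹ and steepens to 0.0760 h⁻¹ between 1.00 h and 1.50 h, a slope greater than the first, which is an induction period.
2. Knee: after 4.00 h the grey run gains 0.00900 h⁻¹, far less than before, so the curve bends near that time.
3. Solution: at 8.00 h, the ochre run holds 39.6% dissolved and unreacted, counted on the flask's charge. The grey run holds about the same, 39.3%, although the ochre run was charged with twice the solid electrophile.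
4. Level: the ochre run also has the flask's free base and protonated nucleophile. I therefore carry its product at 6.00 h, counted on the flask's charge, and call this the reach: 20.0%.

The forecast gives 22% reacted, a little above the reach, and 5% free, adding “but this is a guess”.

The flask gives 21.0% and 3.11%, so both forecast values stand within their margins.

    electrophile + nucleophile → acid set free + product (k = 6.53 M⁻¹ h⁻¹)
    nucleophile + acid set free ⇌ protonated nucleophile, settled at all times (K = 4250 M⁻¹)
    acid set free + free base ⇌ salt of the base, settled at all times (K = 23000 M⁻¹)
    2 nucleophile → homo dimer (k = 4.88 M⁻¹ h⁻¹)
    solid electrophile ⇌ electrophile, rate k5*(cs5 - [electrophile]) while solid is left; crystals form when [electrophile] > cs5 (solubility = 0.180 M, k = 0.516 h⁻¹)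

The reach of 20.0% lies just below the flask's 21.0%. The forecast of the reacted part holds for this charge of solid electrophile: with the other charges and the time held, that answer has moved by 5 points at 0.347 M or at 0.564 M. Carried to a neighbour flask charged with 0.26 M of solid electrophile, the same amount of product counted on that smaller charge makes the reach 33.1%. That neighbour gives 34.7% reacted.

The runs were computed for substances that don't exist, and the scatter is random.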